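The cyclohexane ring is cut at C5–C6 and C8–C8a (quinolinone numbering). This leaves a fully substituted pyridine (the 4-pyridone masked as its benzyl ether) that carries bromine at C8a and a configurationally defined pyridylic chloride at C5, and the three carbons C6–C7–C8 as acryloyltrimethylsilane. In one operation the C8a aryllithium adds to the acylsilane carbonyl (C8), a Brook shift turns the acrylic unit into a siloxyallyl anion, and its C6 terminus displaces the C5 chloride with inversion. The step exploits the ortho relation of C8a and the C5-bearing carbon C4a on the pyridine ring and the oxygen on C8 next to C8a, which is the imprint of an acylsilane.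

Key step: step 10

Remark: (S)-2-methyl-CBS-oxazaborolidine and the (R,R)-TsDPEN ruthenium catalyst are assumed to treat the pyridyl group as the large (aryl) substituent; the mirror-image catalyst would be taken if the facial sense proved opposite.

Step 1
Reactants: 1 3-methoxy-2-methylpyridin-4(1H)-one
Product: 2 5-bromo-3-methoxy-2-methylpyridin-4(1H)-one
Conditions: NBS, DMF, 0 °C to rt
Reagents that add atoms: N-bromosuccinimide, O=C1CCC(=O)N1Br
Why: Electrophilic bromination of the 4-pyridone should take place at C5, the only free enaminone β-carbon, since C3 carries the methoxy group.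

Step 2
Reactants: 2 5-bromo-3-methoxy-2-methylpyridin-4(1H)-one
Product: 3 4-(benzyloxy)-5-bromo-3-methoxy-2-methylpyridine
Conditions: BnBr, Ag2CO3, toluene, 80 °C, dark
Reagents that add atoms: benzyl bromide, BrCc1ccccc1
Why: Alkylation of the silver salt of a pyridone in a non-polar solvent should go to oxygen and give the aromatic 4-benzyloxypyridine (silver-mediated O-alkylation of pyridones).

Step 3
Reactants: 3 4-(benzyloxy)-5-bromo-3-methoxy-2-methylpyridine
Product: 5 4-(benzyloxy)-2,3-dibromo-5-methoxy-6-methylpyridine, via pyridin-2-ylmagnesium chloride 4 (not isolated)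
Conditions: TMPMgCl·LiCl, THF, −30 °C; then BrCl2C–CCl2Br, −30 °C to rt
Reagents that add atoms: 1,2-dibromo-1,1,2,2-tetrachloroethane, BrC(Cl)(Cl)C(Cl)(Cl)Br
Why: The only ring C–H lies between the ring nitrogen and the C–Br bond, so directed magnesiation should give 4 without bromine–magnesium exchange or halogen migration, and 4 takes up bromine from the perhaloethane (deprotonative metalation–halogenation).

Step 4
Reactants: 6 6-phenylhexanoic acid
Product: 8 N-methoxy-N-methyl-6-phenylhexanamide, via acyl imidazole 7 (not isolated)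
Conditions: 1,1'-carbonyldiimidazole, CH2Cl2, rt; then MeNH(OMe)·HCl, rt
Reagents that add atoms: N,O-dimethylhydroxylamine hydrochloride, CNOC.Cl
Why: Activation of the acid as the acyl imidazole and aminolysis is a standard Weinreb amide synthesis.

Step 5
Reactants: 5 4-(benzyloxy)-2,3-dibromo-5-methoxy-6-methylpyridine; 8 N-methoxy-N-methyl-6-phenylhexanamide
Product: 10 1-[4-(benzyloxy)-2-bromo-5-methoxy-6-methylpyridin-3-yl]-6-phenylhexan-1-one, via pyridin-3-ylmagnesium chloride 9 (not isolated)
Conditions: iPrMgCl·LiCl, THF, −40 °C; then 8, −40 °C to rt; aq. NH4Cl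
Reagents that add atoms: none
Why: Bromine–magnesium exchange should occur at C3 of 5, where the aryl anion is flanked by the benzyloxy group and the second bromine (the usual site in 2,3-dibromopyridines), and 9 adds once to the amide (Weinreb ketone synthesis).

Step 6
Reactants: 10 1-[4-(benzyloxy)-2-bromo-5-methoxy-6-methylpyridin-3-yl]-6-phenylhexan-1-one
Product: 11 (1R)-1-[4-(benzyloxy)-2-bromo-5-methoxy-6-methylpyridin-3-yl]-6-phenylhexan-1-ol
Conditions: (S)-2-methyl-CBS-oxazaborolidine (20 mol %), BH3·SMe2, THF, −20 °C; MeOH, then aq. work-up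
Reagents that add atoms: none
Why: Corey–Bakshi–Shibata reduction with the (S)-catalyst should deliver hydride to the face that gives the (R)-carbinol, the twisted di-ortho-substituted pyridyl group acting as the large substituent against the primary alkyl chain.

Step 7
Reactants: 11 (1R)-1-[4-(benzyloxy)-2-bromo-5-methoxy-6-methylpyridin-3-yl]-6-phenylhexan-1-ol
Product: 12 4-(benzyloxy)-2-bromo-3-[(1S)-1-chloro-6-phenylhexyl]-5-methoxy-6-methylpyridine
Conditions: PPh3, NCS, THF, −20 to 0 °C
Reagents that add atoms: N-chlorosuccinimide, O=C1CCC(=O)N1Cl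
Why: Appel-type activation of the hydroxyl group and backside attack by chloride should give the chloride with inversion, the pyridine nitrogen and the bromine disfavouring ionisation.

Step 8
Reactants: 13 trimethyl(prop-2-en-1-yloxy)silane
Product: 15 1-(trimethylsilyl)prop-2-en-1-ol, via lithium alkoxide 14 (not isolated)
Conditions: t-BuLi, THF, −78 to −35 °C; aq. NH4Cl
Reagents that add atoms: none
Why: t-BuLi removes an allylic α-oxy proton and the silyl group shifts from oxygen to the carbanionic carbon (retro-Brook rearrangement) to give alkoxide 14.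

Step 9
Reactants: 15 1-(trimethylsilyl)prop-2-en-1-ol
Product: 16 1-(trimethylsilyl)prop-2-en-1-one
Conditions: (COCl)2, DMSO, CH2Cl2, −78 °C; Et3N
Reagents that add atoms: none
Why: Swern oxidation of the α-silyl carbinol is the standard access to this acylsilane, which is used freshly prepared.

Step 10
Reactants: 12 4-(benzyloxy)-2-bromo-3-[(1S)-1-chloro-6-phenylhexyl]-5-methoxy-6-methylpyridine; 16 1-(trimethylsilyl)prop-2-en-1-one
Product: 21 (5S)-4-(benzyloxy)-3-methoxy-2-methyl-5-(5-phenylpentyl)-6,7-dihydroquinolin-8(5H)-one, via aryllithium 17 (not isolated), via lithium alkoxide 18 (not isolated), via siloxyallyllithium 19 (not isolated), via silyl enol ether 20 (not isolated)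
Conditions: t-BuLi (2.0 equiv), THF/Et2O, −100 °C; then 16, −100 to −20 °C; then dilute aq. HCl, 0 °C
Reagents that add atoms: none
Why: Bromine–lithium exchange at C8a gives 17, which adds 1,2 to the acylsilane carbonyl (C8a–C8); alkoxide 18 undergoes a 1,2-Brook silyl shift because the resulting carbanion is both allylic and 2-pyridylic, and siloxyallyllithium 19 attacks the C5 chloride through its C6 terminus (C5–C6), so that the normally electrophilic acrylic β-carbon is joined to an electrophilic carbon by polarity reversal. The closest known reaction type is the addition of organolithiums to α,β-unsaturated acylsilanes with Brook rearrangement and γ-alkylation of the siloxyallyl anion, as also used in Brook-triggered annulations, here with the alkylation made intramolecular. The ring (C8a, C8, C7, C6, C5, C4a) closes in a 6-(enolendo)-exo-tet mode, with the C7=C8 enol ether bond inside the ring and the chloride leaving outside it. C5 is set by the substrate: backside displacement inverts the (1S)-chloride to the (5S) centre (the descriptor stays S only because the CIP ranks change), while C8 is trigonal at this stage. The step needs 1,2- over 1,4-addition (hard aryllithium, very electrophilic acylsilane carbonyl), a Brook shift faster than O-alkylation of 18 (fast trimethylsilyl shift to a doubly stabilised carbanion, while a tertiary lithium alkoxide is inert to a secondary chloride at −78 °C) and attack through C6 and not C8 (which would close a four-membered ring); exchange at −100 °C with two equivalents of t-BuLi outruns attack on the chloride and destroys the t-BuBr formed. Dilute acid then hydrolyses 20 to ketone 21.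

Step 11
Reactants: 21 (5S)-4-(benzyloxy)-3-methoxy-2-methyl-5-(5-phenylpentyl)-6,7-dihydroquinolin-8(5H)-one
Product: 22 (5S,8R)-4-(benzyloxy)-3-methoxy-2-methyl-5-(5-phenylpentyl)-5,6,7,8-tetrahydroquinolin-8-ol
Conditions: RuCl(p-cymene)[(R,R)-TsDPEN] (1 mol %), HCO2H/Et3N (5:2), CH2Cl2, rt
Reagents that add atoms: none
Why: Noyori-type asymmetric transfer hydrogenation of the pyridyl ketone should set C8 as (R) under catalyst control (pyridine ring as the aryl group of the usual model), which places the hydroxyl cis to the remote C5 chain.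

Step 12
Reactants: 22 (5S,8R)-4-(benzyloxy)-3-methoxy-2-methyl-5-(5-phenylpentyl)-5,6,7,8-tetrahydroquinolin-8-ol
Product: 23 (5S,8R)-8-hydroxy-3-methoxy-2-methyl-5-(5-phenylpentyl)-5,6,7,8-tetrahydroquinolin-4(1H)-one
Conditions: H2 (1 atm), 10% Pd/C, EtOH, rt
Reagents that add atoms: none
Why: Hydrogenolysis of the 4-benzyloxypyridine should release the 4-pyridone under neutral conditions that leave the pyridylic alcohol, the phenyl ring and both stereocentres untouched.

Compound list
1 | 3-methoxy-2-methylpyridin-4(1H)-one | COc1c(C)[nH]ccc1=O | starting material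
2 | 5-bromo-3-methoxy-2-methylpyridin-4(1H)-one | COc1c(C)[nH]cc(Br)c1=O | intermediate
3 | 4-(benzyloxy)-5-bromo-3-methoxy-2-methylpyridine | COc1c(C)ncc(Br)c1OCc1ccccc1 | intermediate
4 | [4-(benzyloxy)-3-bromo-5-methoxy-6-methylpyridin-2-yl]magnesium chloride (not isolated) | COc1c(C)nc([Mg]Cl)c(Br)c1OCc1ccccc1 | intermediate
5 | 4-(benzyloxy)-2,3-dibromo-5-methoxy-6-methylpyridine | COc1c(C)nc(Br)c(Br)c1OCc1ccccc1 | intermediate
6 | 6-phenylhexanoic acid | OC(=O)CCCCCc1ccccc1 | starting material
7 | 1-(1H-imidazol-1-yl)-6-phenylhexan-1-one (not isolated) | O=C(CCCCCc1ccccc1)n1ccnc1 | intermediate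
8 | N-methoxy-N-methyl-6-phenylhexanamide | CON(C)C(=O)CCCCCc1ccccc1 | intermediate
9 | [4-(benzyloxy)-2-bromo-5-methoxy-6-methylpyridin-3-yl]magnesium chloride (not isolated) | COc1c(C)nc(Br)c([Mg]Cl)c1OCc1ccccc1 | intermediate
10 | 1-[4-(benzyloxy)-2-bromo-5-methoxy-6-methylpyridin-3-yl]-6-phenylhexan-1-one | COc1c(C)nc(Br)c(C(=O)CCCCCc2ccccc2)c1OCc1ccccc1 | intermediate
11 | (1R)-1-[4-(benzyloxy)-2-bromo-5-methoxy-6-methylpyridin-3-yl]-6-phenylhexan-1-ol | COc1c(C)nc(Br)c([C@H](O)CCCCCc2ccccc2)c1OCc1ccccc1 | intermediate
12 | 4-(benzyloxy)-2-bromo-3-[(1S)-1-chloro-6-phenylhexyl]-5-methoxy-6-methylpyridine | COc1c(C)nc(Br)c([C@@H](Cl)CCCCCc2ccccc2)c1OCc1ccccc1 | intermediate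
13 | trimethyl(prop-2-en-1-yloxy)silane | C=CCO[Si](C)(C)C | starting material
14 | lithium 1-(trimethylsilyl)prop-2-en-1-olate (not isolated) | C=CC(O[Li])[Si](C)(C)C | intermediate
15 | 1-(trimethylsilyl)prop-2-en-1-ol | C=CC(O)[Si](C)(C)C | intermediate
16 | 1-(trimethylsilyl)prop-2-en-1-one | C=CC(=O)[Si](C)(C)C | intermediate
17 | {4-(benzyloxy)-3-[(1S)-1-chloro-6-phenylhexyl]-5-methoxy-6-methylpyridin-2-yl}lithium (not isolated) | COc1c(C)nc([Li])c([C@@H](Cl)CCCCCc2ccccc2)c1OCc1ccccc1 | intermediate
18 | lithium 1-{4-(benzyloxy)-3-[(1S)-1-chloro-6-phenylhexyl]-5-methoxy-6-methylpyridin-2-yl}-1-(trimethylsilyl)prop-2-en-1-olate (not isolated; either configuration at the carbinol carbon) | COc1c(C)nc(C(O[Li])(C=C)[Si](C)(C)C)c([C@@H](Cl)CCCCCc2ccccc2)c1OCc1ccccc1 | intermediate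
19 | (3-{4-(benzyloxy)-3-[(1S)-1-chloro-6-phenylhexyl]-5-methoxy-6-methylpyridin-2-yl}-3-[(trimethylsilyl)oxy]prop-2-en-1-yl)lithium (not isolated; delocalised allyl anion drawn in its C6-lithio form) | COc1c(C)nc(C(O[Si](C)(C)C)=CC[Li])c([C@@H](Cl)CCCCCc2ccccc2)c1OCc1ccccc1 | intermediate
20 | (5S)-4-(benzyloxy)-3-methoxy-2-methyl-5-(5-phenylpentyl)-8-[(trimethylsilyl)oxy]-5,6-dihydroquinoline (not isolated) | COc1c(C)nc2c(c1OCc1ccccc1)[C@@H](CCCCCc1ccccc1)CC=C2O[Si](C)(C)C | intermediate
21 | (5S)-4-(benzyloxy)-3-methoxy-2-methyl-5-(5-phenylpentyl)-6,7-dihydroquinolin-8(5H)-one | COc1c(C)nc2c(c1OCc1ccccc1)[C@@H](CCCCCc1ccccc1)CCC2=O | intermediate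
22 | (5S,8R)-4-(benzyloxy)-3-methoxy-2-methyl-5-(5-phenylpentyl)-5,6,7,8-tetrahydroquinolin-8-ol | COc1c(C)nc2c(c1OCc1ccccc1)[C@@H](CCCCCc1ccccc1)CC[C@H]2O | intermediate
23 | (5S,8R)-8-hydroxy-3-methoxy-2-methyl-5-(5-phenylpentyl)-5,6,7,8-tetrahydroquinolin-4(1H)-one | COc1c(C)[nH]c2c(c1=O)[C@@H](CCCCCc1ccccc1)CC[C@H]2O | target

Total step count: 12
Longest linear sequence: 9 steps (steps 1, 2, 3, 5, 6, 7, 10, 11, 12)

Steps most likely to fail

1. Step 10. Alkoxide 18 may close onto C5 through oxygen before the silyl shift. The siloxyallyl anion may also be protonated or lose HCl instead of alkylating, and the exchange may be accompanied by attack of t-BuLi on the benzylic chloride. The fallback sets out from 12 and comes back at 21, making the two bonds in separate operations. Chloride 12 is coupled with commercial [2-(1,3-dioxolan-2-yl)ethyl]magnesium bromide under CuI/TMEDA/LiOMe catalysis in THF at 0 °C (substitution with inversion, C5–C6) to give 4-(benzyloxy)-2-bromo-3-[(3S)-1-(1,3-dioxolan-2-yl)-8-phenyloctan-3-yl]-5-methoxy-6-methylpyridine F1. Aqueous HCl in THF frees the aldehyde (4S)-4-[4-(benzyloxy)-2-bromo-5-methoxy-6-methylpyridin-3-yl]-9-phenylnonanal F2. An intramolecular Nozaki–Hiyama–Kishi reaction (CrCl2, catalytic NiCl2, DMF) of the C8a bromide with the aldehyde closes C8–C8a and gives (5S)-4-(benzyloxy)-3-methoxy-2-methyl-5-(5-phenylpentyl)-5,6,7,8-tetrahydroquinolin-8-ol F3 as a mixture of C8 epimers. Dess–Martin periodinane oxidises F3 to ketone 21.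

2. Step 7. The two ortho substituents slow backside attack at the carbinol carbon, so ionisation may compete and erode the configuration, or HCl may be lost to the alkene. The fallback sets out from 10 and comes back at 12. Ketone 10 is reduced with the (R)-configured oxazaborolidine catalyst and BH3·SMe2 to the enantiomeric alcohol (1S)-1-[4-(benzyloxy)-2-bromo-5-methoxy-6-methylpyridin-3-yl]-6-phenylhexan-1-ol F4. F4 is chlorinated with SOCl2 in 1,4-dioxane, where the chlorosulfite collapses with retention (internal substitution) and no backside attack is needed, to give 12.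

3. Step 3. The amide base may remove a proton from the C2 methyl group (lateral metalation) instead of the ring C–H, or metalation may stay incomplete. The fallback sets out from 3 and comes back at 5 without any strong base. mCPBA in CH2Cl2 oxidises 3 to 4-(benzyloxy)-5-bromo-3-methoxy-2-methylpyridine 1-oxide F5. Ts2O and n-Bu4NBr in CH2Cl2 then activate the N-oxide on oxygen, bromide adds to the only free α-position, and loss of TsOH gives 5 (N-oxide-directed α-bromination).

Further compounds
F1 | step 10 | 4-(benzyloxy)-2-bromo-3-[(3S)-1-(1,3-dioxolan-2-yl)-8-phenyloctan-3-yl]-5-methoxy-6-methylpyridine | COc1c(C)nc(Br)c([C@@H](CCCCCc2ccccc2)CCC2OCCO2)c1OCc1ccccc1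
F2 | step 10 | (4S)-4-[4-(benzyloxy)-2-bromo-5-methoxy-6-methylpyridin-3-yl]-9-phenylnonanal | COc1c(C)nc(Br)c([C@@H](CCCCCc2ccccc2)CCC=O)c1OCc1ccccc1
F3 | step 10 | (5S)-4-(benzyloxy)-3-methoxy-2-methyl-5-(5-phenylpentyl)-5,6,7,8-tetrahydroquinolin-8-ol (mixture of C8 epimers) | COc1c(C)nc2c(c1OCc1ccccc1)[C@@H](CCCCCc1ccccc1)CCC2O
F4 | step 7 | (1S)-1-[4-(benzyloxy)-2-bromo-5-methoxy-6-methylpyridin-3-yl]-6-phenylhexan-1-ol | COc1c(C)nc(Br)c([C@@H](O)CCCCCc2ccccc2)c1OCc1ccccc1
F5 | step 3 | 4-(benzyloxy)-5-bromo-3-methoxy-2-methylpyridine 1-oxide | COc1c(C)[n+]([O-])cc(Br)c1OCc1ccccc1
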